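**Plan**

1. Retrosynthesis: the C2–C3 bond of ring C (7-methoxy unit) and the C2''–C3'' bond of ring C'' (dihydroxy unit) are cut first, opening both pyranones to one bis(diazomethyl ketone) in which C2 and C2'' are ArO–CH2–Ar methylenes.
2. Enabling feature: in each pyranone ring, C2 is a benzylic carbon on the ring oxygen O1 and C3 is a CH2 next to the C4 ketone, so a carbene at C3 can insert into an ether-activated benzylic C–H bond.
3. Further cuts: the two O1–C2 benzyl aryl ether bonds (to two 2,6-dihydroxyacetophenones, rings A and A'') and then the C3'–O–C4''' diaryl ether (SNAr).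
4. Forward: the diaryl ether (rings B and B'') is made first, rings A and A'' are attached to its two benzylic arms one after the other, the acetyl groups become diazoacetyl groups, and rings C and C'' close together in one step.
5. Stereochemistry: no stereocentre exists before that step; both (S) centres are set by the chiral dirhodium carboxylate, which chooses between enantiotopic benzylic hydrogens, and neither centre meets base afterwards.

Key step: step 9

Assumption: one enantiomer of the tert-leucinate-derived catalyst is taken to give the (2S) centres, and that is the one used.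

**Route**

Step 1
Reactants: 1 4-(benzyloxy)-3-hydroxybenzaldehyde
Product: 2 2-(benzyloxy)-5-(hydroxymethyl)phenol
Conditions: NaBH4, MeOH, 0 °C
Reagents that add atoms: none
Why: Borohydride reduction of the aryl aldehyde, done before the ether synthesis so that the two benzylic arms of the later diaryl ether differ in oxidation level (CH2OH against CHO).

Step 2
Reactants: 2 2-(benzyloxy)-5-(hydroxymethyl)phenol; 3 4-fluorobenzaldehyde
Product: 4 4-[2-(benzyloxy)-5-(hydroxymethyl)phenoxy]benzaldehyde
Conditions: K2CO3, DMF, 90 °C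
Reagents that add atoms: none
Why: Nucleophilic aromatic substitution (SNAr) in which the phenoxide displaces fluoride para to the formyl group, while the benzylic alcohol, which carbonate does not deprotonate and which sits meta to the phenoxide, stays a spectator.

Step 3
Reactants: 4 4-[2-(benzyloxy)-5-(hydroxymethyl)phenoxy]benzaldehyde; 5 1-(2,6-dihydroxy-4-methoxyphenyl)ethanone
Product: 6 4-[5-[(2-acetyl-3-hydroxy-5-methoxyphenoxy)methyl]-2-(benzyloxy)phenoxy]benzaldehyde
Conditions: 5 (1.5 equiv), PPh3, DIAD, THF, 0 °C to rt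
Reagents that add atoms: none
Why: Mitsunobu etherification of the acidic ortho-acyl phenol by the activated benzylic alcohol, expected to stop at the mono-ether because the remaining hydroxyl of 6 is hydrogen-bonded to the acetyl group and flanked by it, with the aldehyde untouched under these neutral conditions.

Step 4
Reactants: 6 4-[5-[(2-acetyl-3-hydroxy-5-methoxyphenoxy)methyl]-2-(benzyloxy)phenoxy]benzaldehyde
Product: 7 1-[2-[[4-(benzyloxy)-3-[4-(hydroxymethyl)phenoxy]phenyl]methoxy]-6-hydroxy-4-methoxyphenyl]ethanone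
Conditions: NaBH4 (0.5 equiv), THF–MeOH, −20 °C
Reagents that add atoms: none
Why: Chemoselective borohydride reduction, since the aryl aldehyde is far more electrophilic than the di-ortho-substituted, hydrogen-bonded and strongly donor-substituted aryl methyl ketone.

Step 5
Reactants: 8 1-(2,4,6-trihydroxyphenyl)ethanone
Product: 9 1-[4-(benzyloxy)-2,6-dihydroxyphenyl]ethanone
Conditions: BnBr (1.0 equiv), K2CO3 (1.0 equiv), acetone, reflux
Reagents that add atoms: benzyl bromide, BrCc1ccccc1
Why: Williamson ether synthesis directed to the 4-hydroxyl, the most acidic one and the only one not hydrogen-bonded to the acetyl group, by using one equivalent each of base and bromide.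

Step 6
Reactants: 7 1-[2-[[4-(benzyloxy)-3-[4-(hydroxymethyl)phenoxy]phenyl]methoxy]-6-hydroxy-4-methoxyphenyl]ethanone; 9 1-[4-(benzyloxy)-2,6-dihydroxyphenyl]ethanone
Product: 10 1-[2-({4-[5-({2-acetyl-3-hydroxy-5-methoxyphenoxy}methyl)-2-(benzyloxy)phenoxy]phenyl}methoxy)-4-(benzyloxy)-6-hydroxyphenyl]ethanone
Conditions: 9 (2 equiv), PPh3, DIAD, THF, 0 °C to rt
Reagents that add atoms: none
Why: Second Mitsunobu etherification, in which 9 (two equivalent acidic hydroxyls, used in excess) should outcompete the single chelated and more hindered phenol of 7 for the activated benzylic alcohol and again stop at the mono-ether.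

Step 7
Reactants: 10 the bis(hydroxyaryl methyl ketone) from step 6
Product: 11 the bis(tert-butyldimethylsilyl) ether of 10 (both phenols silylated)
Conditions: TBSCl, imidazole, DMAP (cat.), DMF, 40 °C
Reagents that add atoms: tert-butyldimethylsilyl chloride, CC(C)(C)[Si](C)(C)Cl
Why: Imidazole-mediated silylation of both chelated phenols, which masks the only O–H bonds (O–H insertion sites for the later carbenes) as bulky, weakly basic silyl ethers that offer no reactive C–H bond.

Step 8
Reactants: 11 the bis(silyl ether) bis(methyl ketone)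
Product: 13 the bis(diazomethyl ketone) in which each COCH3 of 11 has become COCHN2, via bis(trifluoroacetyl) diketone 12 (not isolated)
Conditions: LiN(SiMe3)2, THF, −78 °C, then CF3CO2CH2CF3; aq. HCl work-up; MsN3, Et3N, H2O, MeCN, rt
Reagents that add atoms: methanesulfonyl azide, CS(=O)(=O)N=[N+]=[N-] (both N2 units of 13); 2,2,2-trifluoroethyl trifluoroacetate, O=C(OCC(F)(F)F)C(F)(F)F (the CF3CO groups of 12, lost again on the way to 13)
Why: Deacylative Regitz diazo transfer, in which the kinetic lithium enolates of both methyl ketones undergo Claisen trifluoroacetylation and the resulting 1,3-diketones take the diazo group from the sulfonyl azide with loss of the trifluoroacetyl group, which avoids ester hydrolysis, acid chlorides and diazomethane.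

Step 9
Reactants: 13 the bis(diazomethyl ketone)
Product: 14 (2S)-2-[4-(benzyloxy)-3-[4-[(2S)-7-(benzyloxy)-5-[(tert-butyldimethylsilyl)oxy]-4-oxochroman-2-yl]phenoxy]phenyl]-5-[(tert-butyldimethylsilyl)oxy]-7-methoxychroman-4-one
Conditions: Rh2(PTTL)4 (2 mol %, enantiomer giving 14; PTTL = N-phthaloyl-tert-leucinate), CH2Cl2, 0 °C, syringe-pump addition of 13 at high dilution
Reagents that add atoms: none
Why: Each diazo ketone loses N2 on the dirhodium core to give an electrophilic rhodium carbene at the future C3 (C3''), which inserts into a benzylic C–H bond of the neighbouring ArO–CH2–Ar group through a three-centre, hydride-transfer-like transition state and so forms C2–C3 and C2''–C3''. The closest known reaction type is the intramolecular C–H insertion of ortho-alkoxyaryl α-diazo ketones under chiral dirhodium tetracarboxylate catalysis, which gives chroman-4-ones. Ring C and ring C'' each close as a six-membered ring by 1,6-insertion, with the C4a–C8a arene bond and O1 already in the tether, so the benzylic methylene can only give the pyranone. Each new stereocentre (C2, C2'') is set by the catalyst alone, whose tert-leucinate ligands should let the carbene reach only one of the two enantiotopic benzylic hydrogens; because the two sites react independently, the minor sense of each event ends up mainly in the (2S,2''R) and (2R,2''S) diastereomers, which raises the enantiopurity of the (2S,2''S) product. The step needs C–H insertion to win over carbene attack on an oxygen lone pair (oxonium ylide, then 1,2-benzyl shift to a benzofuran-3-one) and over carbene dimerisation: the ether oxygens are weakly basic because they are conjugated to an acyl-bearing arene, the C–H bonds are made hydridic by the para-benzyloxy and para-aryloxy groups of rings B and B'', the other ortho oxygen is shielded as a bulky silyl ether, and slow addition keeps the carbenes apart. The benzyl groups on O4' and O7'' lie out of intramolecular reach of either carbene.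

Step 10
Reactants: 14 the bis(silyl) dibenzyl bis-flavanone
Product: 15 (2S)-2-[4-(benzyloxy)-3-[4-[(2S)-7-(benzyloxy)-5-hydroxy-4-oxochroman-2-yl]phenoxy]phenyl]-5-hydroxy-7-methoxychroman-4-one
Conditions: TBAF, AcOH (1:1), THF, 0 °C
Reagents that add atoms: none
Why: Fluoride-induced cleavage of the two aryl silyl ethers, buffered with acetic acid so that no phenoxide or enolate can open the pyranone rings by retro-oxa-Michael (E1cB) reaction and scramble C2 and C2''.

Step 11
Reactants: 15 the 4',7''-di-O-benzyl bis-flavanone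
Product: 16 7-O-methyltetrahydroochnaflavone, (2S)-2-[3-[4-[(2S)-5,7-dihydroxy-4-oxochroman-2-yl]phenoxy]-4-hydroxyphenyl]-5-hydroxy-7-methoxychroman-4-one
Conditions: H2 (1 atm), Pd/C, EtOAc–THF, rt
Reagents that add atoms: none
Why: Hydrogenolysis of the two benzyl aryl ethers under neutral conditions, which should be faster than cleavage of the cyclic benzylic C2–O1 bonds or reduction of the aryl ketones and leaves both stereocentres untouched.

**Compound list**

1 | 4-(benzyloxy)-3-hydroxybenzaldehyde | O=Cc1ccc(OCc2ccccc2)c(O)c1 | starting material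
2 | 2-(benzyloxy)-5-(hydroxymethyl)phenol | OCc1ccc(OCc2ccccc2)c(O)c1 | intermediate
3 | 4-fluorobenzaldehyde | O=Cc1ccc(F)cc1 | starting material
4 | 4-[2-(benzyloxy)-5-(hydroxymethyl)phenoxy]benzaldehyde | O=Cc1ccc(Oc2cc(CO)ccc2OCc2ccccc2)cc1 | intermediate
5 | 1-(2,6-dihydroxy-4-methoxyphenyl)ethanone | COc1cc(O)c(C(C)=O)c(O)c1 | starting material
6 | 4-[5-[(2-acetyl-3-hydroxy-5-methoxyphenoxy)methyl]-2-(benzyloxy)phenoxy]benzaldehyde | COc1cc(O)c(C(C)=O)c(c1)OCc1ccc(OCc2ccccc2)c(Oc2ccc(C=O)cc2)c1 | intermediate
7 | 1-[2-[[4-(benzyloxy)-3-[4-(hydroxymethyl)phenoxy]phenyl]methoxy]-6-hydroxy-4-methoxyphenyl]ethanone | COc1cc(O)c(C(C)=O)c(c1)OCc1ccc(OCc2ccccc2)c(Oc2ccc(CO)cc2)c1 | intermediate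
8 | 1-(2,4,6-trihydroxyphenyl)ethanone | CC(=O)c1c(O)cc(O)cc1O | starting material
9 | 1-[4-(benzyloxy)-2,6-dihydroxyphenyl]ethanone | CC(=O)c1c(O)cc(OCc2ccccc2)cc1O | intermediate
10 | 1-[2-({4-[5-({2-acetyl-3-hydroxy-5-methoxyphenoxy}methyl)-2-(benzyloxy)phenoxy]phenyl}methoxy)-4-(benzyloxy)-6-hydroxyphenyl]ethanone | COc1cc(O)c(C(C)=O)c(c1)OCc1ccc(OCc2ccccc2)c(Oc2ccc(COc3cc(OCc4ccccc4)cc(O)c3C(C)=O)cc2)c1 | intermediate
11 | bis(tert-butyldimethylsilyl) ether of 10 (both phenols silylated) | COc1cc(O[Si](C)(C)C(C)(C)C)c(C(C)=O)c(c1)OCc1ccc(OCc2ccccc2)c(Oc2ccc(COc3cc(OCc4ccccc4)cc(O[Si](C)(C)C(C)(C)C)c3C(C)=O)cc2)c1 | intermediate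
12 | bis(trifluoroacetyl) diketone: each COCH3 of 11 as COCH2COCF3 (drawn as the diketo tautomer; formed in the flask in step 8) | COc1cc(O[Si](C)(C)C(C)(C)C)c(C(=O)CC(=O)C(F)(F)F)c(c1)OCc1ccc(OCc2ccccc2)c(Oc2ccc(COc3cc(OCc4ccccc4)cc(O[Si](C)(C)C(C)(C)C)c3C(=O)CC(=O)C(F)(F)F)cc2)c1 | intermediate
13 | bis(diazomethyl ketone): each COCH3 of 11 as COCHN2 | COc1cc(O[Si](C)(C)C(C)(C)C)c(C(=O)C=[N+]=[N-])c(c1)OCc1ccc(OCc2ccccc2)c(Oc2ccc(COc3cc(OCc4ccccc4)cc(O[Si](C)(C)C(C)(C)C)c3C(=O)C=[N+]=[N-])cc2)c1 | intermediate
14 | (2S)-2-[4-(benzyloxy)-3-[4-[(2S)-7-(benzyloxy)-5-[(tert-butyldimethylsilyl)oxy]-4-oxochroman-2-yl]phenoxy]phenyl]-5-[(tert-butyldimethylsilyl)oxy]-7-methoxychroman-4-one | COc1cc(O[Si](C)(C)C(C)(C)C)c2c(c1)O[C@H](c1ccc(OCc3ccccc3)c(Oc3ccc([C@@H]4CC(=O)c5c(O[Si](C)(C)C(C)(C)C)cc(OCc6ccccc6)cc5O4)cc3)c1)CC2=O | intermediate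
15 | (2S)-2-[4-(benzyloxy)-3-[4-[(2S)-7-(benzyloxy)-5-hydroxy-4-oxochroman-2-yl]phenoxy]phenyl]-5-hydroxy-7-methoxychroman-4-one | COc1cc(O)c2c(c1)O[C@H](c1ccc(OCc3ccccc3)c(Oc3ccc([C@@H]4CC(=O)c5c(O)cc(OCc6ccccc6)cc5O4)cc3)c1)CC2=O | intermediate
16 | 7-O-methyltetrahydroochnaflavone, (2S,2''S) | COc1cc(O)c2c(c1)O[C@H](c1ccc(O)c(Oc3ccc([C@@H]4CC(=O)c5c(O)cc(O)cc5O4)cc3)c1)CC2=O | target

**Step count and risks**

Total step count: 11. Longest linear sequence: 10 steps (steps 1–4 and 6–11, from 1); step 5 is a one-step side branch.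

The three steps most likely to fail:

Step 9. The rhodium carbene may be captured by a lone pair of the aryl ether oxygen (oxonium ylide, then 1,2-shift of the benzyl group to a 2-benzylbenzofuran-3-one) faster than it inserts, or the catalyst may distinguish the enantiotopic hydrogens poorly so that all four stereoisomers form. The fallback gives up the carbene and closes the rings at O1–C2 by the chalcone route. It sets out from 4 and uses 9 and 5 again. Claisen–Schmidt condensation (KOH, EtOH–H2O) of the aldehyde of 4 with 9 should give the hydroxymethyl chalcone F1. MnO2 then oxidises its benzylic alcohol to the chalcone aldehyde F2, and a second Claisen–Schmidt condensation with 5 gives the bis(2',6'-dihydroxychalcone) F3. NaOAc in refluxing EtOH closes both rings by 6-endo-trig oxa-Michael addition and comes back to the route at 15, here as a mixture of stereoisomers. The (2S,2''S) isomer is taken by preparative HPLC on a chiral stationary phase, and the other isomers are re-equilibrated with base through F3 and recycled.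

Step 8. The lithium enolates next to the silyl ethers may take over the silyl group from the phenolic oxygen (1,5 O-to-O transfer), or be acylated at only one of the two sites, so that desilylated and mono-diazo material builds up. The fallback activates the methyl ketones without any strong base. It sets out from 11: heating with N,N-dimethylformamide dimethyl acetal should give the bis(enaminone) F4. Tosyl azide then transfers the diazo group by cycloaddition to the enamine double bond and cycloreversion, which comes back to the route at 13.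

Step 6. The activated benzylic alcohol of 7 may be captured by the free phenol of a second molecule of 7, or by both hydroxyls of 9, so that oligomers and bis-ethers form in place of 10. The fallback removes the competing phenol before the second arm is made. It sets out from 6: silylation (TBSCl, imidazole, DMF) gives the silyl ether aldehyde F5, and NaBH4 at −20 °C gives the silyl ether benzylic alcohol F6. Mitsunobu etherification with 9 gives the mono-silylated diether F7, and silylation of its remaining phenol comes back to the route at 11.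

**Further compounds**

F1 | step 9 | (E)-1-[4-(benzyloxy)-2,6-dihydroxyphenyl]-3-[4-[2-(benzyloxy)-5-(hydroxymethyl)phenoxy]phenyl]prop-2-en-1-one | OCc1ccc(OCc2ccccc2)c(Oc2ccc(/C=C/C(=O)c3c(O)cc(OCc4ccccc4)cc3O)cc2)c1
F2 | step 9 | 4-(benzyloxy)-3-[4-[(E)-3-[4-(benzyloxy)-2,6-dihydroxyphenyl]-3-oxoprop-1-enyl]phenoxy]benzaldehyde | O=Cc1ccc(OCc2ccccc2)c(Oc2ccc(/C=C/C(=O)c3c(O)cc(OCc4ccccc4)cc3O)cc2)c1
F3 | step 9 | (E)-1-[4-(benzyloxy)-2,6-dihydroxyphenyl]-3-[4-[2-(benzyloxy)-5-[(E)-3-(2,6-dihydroxy-4-methoxyphenyl)-3-oxoprop-1-enyl]phenoxy]phenyl]prop-2-en-1-one | COc1cc(O)c(C(=O)/C=C/c2ccc(OCc3ccccc3)c(Oc3ccc(/C=C/C(=O)c4c(O)cc(OCc5ccccc5)cc4O)cc3)c2)c(O)c1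
F4 | step 8 | bis(enaminone) of 11: each COCH3 as (E)-COCH=CHN(CH3)2 | COc1cc(O[Si](C)(C)C(C)(C)C)c(C(=O)/C=C/N(C)C)c(c1)OCc1ccc(OCc2ccccc2)c(Oc2ccc(COc3cc(OCc4ccccc4)cc(O[Si](C)(C)C(C)(C)C)c3C(=O)/C=C/N(C)C)cc2)c1
F5 | step 6 | 4-[5-[(2-acetyl-3-[(tert-butyldimethylsilyl)oxy]-5-methoxyphenoxy)methyl]-2-(benzyloxy)phenoxy]benzaldehyde | COc1cc(O[Si](C)(C)C(C)(C)C)c(C(C)=O)c(c1)OCc1ccc(OCc2ccccc2)c(Oc2ccc(C=O)cc2)c1
F6 | step 6 | 1-[2-[[4-(benzyloxy)-3-[4-(hydroxymethyl)phenoxy]phenyl]methoxy]-6-[(tert-butyldimethylsilyl)oxy]-4-methoxyphenyl]ethanone | COc1cc(O[Si](C)(C)C(C)(C)C)c(C(C)=O)c(c1)OCc1ccc(OCc2ccccc2)c(Oc2ccc(CO)cc2)c1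
F7 | step 6 | mono(tert-butyldimethylsilyl) ether of 10, silylated on the methoxy-bearing ring only | COc1cc(O[Si](C)(C)C(C)(C)C)c(C(C)=O)c(c1)OCc1ccc(OCc2ccccc2)c(Oc2ccc(COc3cc(OCc4ccccc4)cc(O)c3C(C)=O)cc2)c1
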